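**Retrosynthetic overview**
1. Target 18 ⇐ bis-MOM ketone 17 ⇐ cis-isoflavan-4-ol 16 ⇐ isoflavone 14: C3 is set last by asymmetric transfer hydrogenation with dynamic kinetic resolution, then C4 is re-oxidised and the phenols are freed.
2. Isoflavone 14 ⇐ Suzuki–Miyaura coupling (C3–C1' bond) of 3-iodochromone 13 (rings A and C) with chromen-6-yl boronate 9 (ring B with its dimethylpyran ring).
3. Dimethylpyran ring of chromene 8 ⇐ fluoro aldehyde 2 plus the C4O unit of chlorohydrin 3, joined in one flask at C4–C3 (which becomes the C3=C4 alkene) and at O1–C8a.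
4. Enabling feature: in the chromene unit (O1, C2, C3, C4, C4a, C8a) C4 and O1 sit on the ortho neighbours C4a and C8a of ring B, and C2 is a fully substituted carbinol carbon. An aldehyde carbon beside a C–F carbon therefore matches the 1,3-C,O-dianion LiCH2–C(CH3)2–OLi; the two methyl groups favour six-ring closure and O1 then assists loss of the C4 oxygen toward C3.
5. Ring order: ring C (step 6) and the dimethylpyran ring (step 2) on separate branches, union of the halves (step 7), stereocentre (step 8).

Key step: step 2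

Assumption: the (S,S)-TsDPEN ruthenium catalyst is taken to deliver hydride to the chromanone carbonyl in the same sense as to simple aryl alkyl ketones (4S), so that the cis-selective dynamic kinetic resolution gives 3S; the mirror-image ligand would be used if the sense were the opposite. Compounds 1, 3 and 10 are taken as commercial. Chromene numbering is used for the dimethylpyran unit.

**Step 1**
Reactants: 1 2-fluoro-3-hydroxybenzaldehyde
Product: 2 2-fluoro-3-(methoxymethoxy)benzaldehyde
Conditions: MOMCl, i-Pr2NEt, CH2Cl2, 0 → 25 °C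
Reagents that add atoms: chloromethyl methyl ether (MOMCl), COCCl
Why: O-alkylation of the phenol with the chloromethyl ether (MOM protection) is routine and gives an ether that should withstand the organolithium, tert-butoxide and palladium steps.

**Step 2**
Reactants: 2 2-fluoro-3-(methoxymethoxy)benzaldehyde; 3 1-chloro-2-methylpropan-2-ol
Product: 8 8-(methoxymethoxy)-2,2-dimethyl-2H-chromene, via lithio alkoxide 4 (not isolated), via diolate adduct 5 (not isolated), via chroman-4-olate 6 (not isolated), via chromanyl mesylate 7 (not isolated)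
Conditions: 3, n-BuLi, THF, −78 °C; lithium naphthalenide (LiC10H8, 2 equiv), −78 °C; add 2, −78 °C; KOt-Bu, DMPU, −78 → 70 °C; then MsCl, Et3N, 0 → 25 °C
Reagents that add atoms: none
Why: Chlorine–lithium exchange on the lithium alkoxide of 3 gives the C,O-dianion 4, whose carbanion adds to the aldehyde of 2 at −78 °C (C4–C3) faster than 4 can lose Li2O; after cation exchange to potassium in DMPU the tertiary alkoxide of 5 attacks the fluorine-bearing C8a by addition–elimination (O1–C8a), and mesylation of the benzylic alkoxide 6 followed by base-induced loss of methanesulfonate from 7 turns the new C4–C3 bond into the alkene. The closest known reaction types are the addition of β-lithioalkoxides made from chlorohydrins to aldehydes, the alkoxide-mediated intramolecular SNAr etherification of non-activated 2-fluoroaryl alkanols to chromans, and the MsCl/Et3N dehydration of chroman-4-ols. The pyran ring closes as a six-membered ring by ipso attack of O1 on the arene carbon C8a, helped by the gem-dimethyl group at C2. No stereocentre survives, since the racemic carbinol carbon C4 of 5, 6 and 7 becomes sp2. The step needs carbon before oxygen attack of the dianion (the carbanion is by far the stronger nucleophile), closure only at C8a (the only C–F carbon, flanked on both sides so that no aryne can form) and elimination only toward C3 (the only β-hydrogens, with the developing C4 cation stabilised by O1 through C8a–C4a).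

**Step 3**
Reactants: 8 8-(methoxymethoxy)-2,2-dimethyl-2H-chromene
Product: 9 2-[8-(methoxymethoxy)-2,2-dimethyl-2H-chromen-6-yl]-4,4,5,5-tetramethyl-1,3,2-dioxaborolane
Conditions: B2pin2, [Ir(OMe)(cod)]2 (cat.), 4,4'-di-tert-butyl-2,2'-bipyridine (cat.), THF, 50 °C
Reagents that add atoms: bis(pinacolato)diboron, CC1(C)OB(OC1(C)C)B1OC(C)(C)C(C)(C)O1
Why: Iridium-catalysed aromatic C–H borylation is governed by sterics and should go to C6, the only ring C–H without an ortho substituent, in preference to the hindered alkene C–H bonds.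

**Step 4**
Reactants: 10 1-(2,4-dihydroxy-6-methoxyphenyl)ethan-1-one
Product: 11 1-[2-hydroxy-6-methoxy-4-(methoxymethoxy)phenyl]ethan-1-one
Conditions: MOMCl (1 equiv), i-Pr2NEt, CH2Cl2, 0 °C
Reagents that add atoms: chloromethyl methyl ether (MOMCl), COCCl
Why: The 4-hydroxyl is free while the 2-hydroxyl is held in a hydrogen bond to the ketone, so one equivalent of MOMCl should etherify only the former (selective MOM protection).

**Step 5**
Reactants: 11 1-[2-hydroxy-6-methoxy-4-(methoxymethoxy)phenyl]ethan-1-one
Product: 12 (E)-3-(dimethylamino)-1-[2-hydroxy-6-methoxy-4-(methoxymethoxy)phenyl]prop-2-en-1-one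
Conditions: Me2NCH(OMe)2, toluene, 95 °C
Reagents that add atoms: N,N-dimethylformamide dimethyl acetal, COC(OC)N(C)C
Why: Condensation of the methyl ketone with the formamide acetal gives the (E)-enaminone and leaves the chelated phenol free for ring closure.

**Step 6**
Reactants: 12 (E)-3-(dimethylamino)-1-[2-hydroxy-6-methoxy-4-(methoxymethoxy)phenyl]prop-2-en-1-one
Product: 13 3-iodo-5-methoxy-7-(methoxymethoxy)-4H-chromen-4-one
Conditions: I2, CHCl3, 25 °C
Reagents that add atoms: iodine, II
Why: Iodine attacks the enaminone α-carbon, the phenol closes ring C by oxa-Michael addition to the iminium carbon and dimethylamine is lost (iodocyclisation of 2-hydroxyaryl enaminones to 3-iodochromones).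

**Step 7**
Reactants: 13 3-iodo-5-methoxy-7-(methoxymethoxy)-4H-chromen-4-one; 9 2-[8-(methoxymethoxy)-2,2-dimethyl-2H-chromen-6-yl]-4,4,5,5-tetramethyl-1,3,2-dioxaborolane
Product: 14 5-methoxy-7-(methoxymethoxy)-3-[8-(methoxymethoxy)-2,2-dimethyl-2H-chromen-6-yl]-4H-chromen-4-one
Conditions: Pd(dppf)Cl2 (cat.), K2CO3, 1,4-dioxane/H2O, 80 °C
Reagents that add atoms: none
Why: Suzuki–Miyaura coupling of a 3-iodochromone with an electron-rich aryl boronate is the standard isoflavone synthesis and should form the C3–C1' bond without touching the MOM ethers or the chromene alkene.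

**Step 8**
Reactants: 14 5-methoxy-7-(methoxymethoxy)-3-[8-(methoxymethoxy)-2,2-dimethyl-2H-chromen-6-yl]-4H-chromen-4-one
Product: 16 (3S,4S)-5-methoxy-7-(methoxymethoxy)-3-[8-(methoxymethoxy)-2,2-dimethyl-2H-chromen-6-yl]chroman-4-ol, via racemic isoflavanone 15 (not isolated)
Conditions: RuCl(p-cymene)[(S,S)-TsDPEN] (cat.), HCO2H/Et3N (1:1), EtOAc, 40 °C
Reagents that add atoms: none
Why: The ruthenium hydride first reduces C2=C3 in a conjugate manner to isoflavanone 15, which racemises through its enol under Et3N while the (S,S)-ligand directs hydride to one face of C4 of the 3S enantiomer, anti to the 3-aryl group (asymmetric transfer hydrogenation with dynamic kinetic resolution), so that the cis (3S,4S) alcohol should result and the isolated chromene alkene is not reduced.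

**Step 9**
Reactants: 16 (3S,4S)-5-methoxy-7-(methoxymethoxy)-3-[8-(methoxymethoxy)-2,2-dimethyl-2H-chromen-6-yl]chroman-4-ol
Product: 17 (3S)-5-methoxy-7-(methoxymethoxy)-3-[8-(methoxymethoxy)-2,2-dimethyl-2H-chromen-6-yl]chroman-4-one
Conditions: Dess–Martin periodinane, pyridine, CH2Cl2, 0 °C
Reagents that add atoms: none
Why: Dess–Martin oxidation of the benzylic alcohol under pyridine-buffered, non-enolising conditions returns the C4 ketone and should leave the C3 stereocentre set in step 8 untouched.

**Step 10**
Reactants: 17 (3S)-5-methoxy-7-(methoxymethoxy)-3-[8-(methoxymethoxy)-2,2-dimethyl-2H-chromen-6-yl]chroman-4-one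
Product: 18 (3S)-7-hydroxy-3-(8-hydroxy-2,2-dimethyl-2H-chromen-6-yl)-5-methoxychroman-4-one
Conditions: ZnBr2, n-PrSH, CH2Cl2, 0 → 25 °C
Reagents that add atoms: none
Why: Zinc bromide activates the acetal oxygen and the thiol takes up the methoxymethyl group (Lewis acid/thiol MOM cleavage), a fast and nearly neutral deprotection chosen so that the epimerisable C3 stereocentre, the aryl methyl ether and the chromene should not be affected.

**Compound list**
1 | 2-fluoro-3-hydroxybenzaldehyde | O=Cc1cccc(O)c1F | starting material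
2 | 2-fluoro-3-(methoxymethoxy)benzaldehyde | O=Cc1cccc(OCOC)c1F | intermediate
3 | 1-chloro-2-methylpropan-2-ol | CC(C)(O)CCl | starting material
4 | lithium 1-lithio-2-methylpropan-2-olate | [Li]CC(C)(C)O[Li] | intermediate
5 | dilithium 1-[2-fluoro-3-(methoxymethoxy)phenyl]-3-methylbutane-1,3-diolate (racemic) | COCOc1cccc(C(O[Li])CC(C)(C)O[Li])c1F | intermediate
6 | potassium 8-(methoxymethoxy)-2,2-dimethylchroman-4-olate (racemic) | COCOc1cccc2C([O-])CC(C)(C)Oc12.[K+] | intermediate
7 | 8-(methoxymethoxy)-2,2-dimethylchroman-4-yl methanesulfonate (racemic) | COCOc1cccc2C(OS(C)(=O)=O)CC(C)(C)Oc12 | intermediate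
8 | 8-(methoxymethoxy)-2,2-dimethyl-2H-chromene | COCOc1cccc2C=CC(C)(C)Oc12 | intermediate
9 | 2-[8-(methoxymethoxy)-2,2-dimethyl-2H-chromen-6-yl]-4,4,5,5-tetramethyl-1,3,2-dioxaborolane | CC1(C)OB(OC1(C)C)c1cc(OCOC)c2OC(C)(C)C=Cc2c1 | intermediate
10 | 1-(2,4-dihydroxy-6-methoxyphenyl)ethan-1-one | CC(=O)c1c(O)cc(O)cc1OC | starting material
11 | 1-[2-hydroxy-6-methoxy-4-(methoxymethoxy)phenyl]ethan-1-one | CC(=O)c1c(O)cc(OCOC)cc1OC | intermediate
12 | (E)-3-(dimethylamino)-1-[2-hydroxy-6-methoxy-4-(methoxymethoxy)phenyl]prop-2-en-1-one | CN(C)/C=C/C(=O)c1c(O)cc(OCOC)cc1OC | intermediate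
13 | 3-iodo-5-methoxy-7-(methoxymethoxy)-4H-chromen-4-one | COCOc1cc(OC)c2c(c1)occ(I)c2=O | intermediate
14 | 5-methoxy-7-(methoxymethoxy)-3-[8-(methoxymethoxy)-2,2-dimethyl-2H-chromen-6-yl]-4H-chromen-4-one | COCOc1cc(OC)c2c(c1)occ(-c1cc(OCOC)c3OC(C)(C)C=Cc3c1)c2=O | intermediate
15 | 5-methoxy-7-(methoxymethoxy)-3-[8-(methoxymethoxy)-2,2-dimethyl-2H-chromen-6-yl]chroman-4-one (racemic) | COc1cc(OCOC)cc2OCC(c3cc(OCOC)c4OC(C)(C)C=Cc4c3)C(=O)c12 | intermediate
16 | (3S,4S)-5-methoxy-7-(methoxymethoxy)-3-[8-(methoxymethoxy)-2,2-dimethyl-2H-chromen-6-yl]chroman-4-ol (cis) | COc1cc(OCOC)cc2c1[C@@H](O)[C@@H](c1cc(OCOC)c3c(c1)C=CC(C)(C)O3)CO2 | intermediate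
17 | (3S)-5-methoxy-7-(methoxymethoxy)-3-[8-(methoxymethoxy)-2,2-dimethyl-2H-chromen-6-yl]chroman-4-one | COc1cc(OCOC)cc2c1C(=O)[C@@H](c1cc(OCOC)c3c(c1)C=CC(C)(C)O3)CO2 | intermediate
18 | (3S)-7-hydroxy-3-(8-hydroxy-2,2-dimethyl-2H-chromen-6-yl)-5-methoxychroman-4-one | COc1cc(O)cc2c1C(=O)[C@@H](c1cc(O)c3c(c1)C=CC(C)(C)O3)CO2 | target

**Step count**
Total steps: 10. Longest linear sequence: 7 steps (1 → 2 → 8 → 9 → 14 → 16 → 17 → 18, or equally 10 → 11 → 12 → 13 → 14 → 16 → 17 → 18).

**Steps most likely to fail**

Step 2. The lithio alkoxide may lose Li2O (β-elimination to isobutene) before it meets the aldehyde. Fluoride displacement at the doubly flanked, non-activated C8a may also be too slow, so that the diolate decomposes or tert-butoxide competes. The fallback uses known chemistry and sets out from 2. The potassium alkoxide of 2-methylbut-3-en-2-ol (KH, THF/DMF, 0 → 25 °C) displaces fluoride while the ortho aldehyde still activates C8a, which should give 3-(methoxymethoxy)-2-[(2-methylbut-3-en-2-yl)oxy]benzaldehyde F1. Wittig methylenation (Ph3P=CH2, THF) should give 1-ethenyl-3-(methoxymethoxy)-2-[(2-methylbut-3-en-2-yl)oxy]benzene F2. Ring-closing metathesis with second-generation Grubbs catalyst, (H2IMes)(PCy3)Cl2Ru=CHPh, in CH2Cl2 at 40 °C then closes C3=C4 and comes back to the route at 8.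

Step 3. The iridium boryl species and the pinacolborane formed may hydroborate or borylate the C3=C4 alkene, which would erode site selectivity. The fallback installs boron before the alkene exists and sets out from 2. The annulation of step 2 is run up to the fluoride displacement and quenched with aqueous NH4Cl, which should give 8-(methoxymethoxy)-2,2-dimethylchroman-4-ol F3 (racemic). Borylation under the conditions of step 3, with extra B2pin2 for the hydroxyl, should give 8-(methoxymethoxy)-2,2-dimethyl-6-(4,4,5,5-tetramethyl-1,3,2-dioxaborolan-2-yl)chroman-4-ol F4. Suzuki–Miyaura coupling with 13 (Pd(dppf)Cl2, K2CO3) should give 3-[4-hydroxy-8-(methoxymethoxy)-2,2-dimethylchroman-6-yl]-5-methoxy-7-(methoxymethoxy)-4H-chromen-4-one F5. Dehydration with MsCl/Et3N comes back to the route at 14.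

Step 8. Hydride transfer to the C4 carbonyl beside the 5-methoxy group may be slow, so that reduction and enol racemisation fall out of step and facial selectivity is poor. The electron-rich benzylic alcohol may also ionise in the formate medium and lose water. The fallback sets the stereocentre by protonation and sets out from 14. Conjugate reduction with LiBH(s-Bu)3 (THF, −78 °C) and trapping with Me3SiCl should give 5-methoxy-7-(methoxymethoxy)-3-[8-(methoxymethoxy)-2,2-dimethyl-2H-chromen-6-yl]-4-(trimethylsilyloxy)-2H-chromene F6. Catalytic enantioselective protonation of this silyl enol ether with a chiral BINOL-derived N-triflyl thiophosphoramide and phenol as the proton source (toluene, 25 °C) comes back to the route at 17, with the catalyst enantiomer chosen for 3S.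

**Further compounds**
F1 | step 2 | 3-(methoxymethoxy)-2-[(2-methylbut-3-en-2-yl)oxy]benzaldehyde | C=CC(C)(C)Oc1c(C=O)cccc1OCOC
F2 | step 2 | 1-ethenyl-3-(methoxymethoxy)-2-[(2-methylbut-3-en-2-yl)oxy]benzene | C=CC(C)(C)Oc1c(C=C)cccc1OCOC
F3 | step 3 | 8-(methoxymethoxy)-2,2-dimethylchroman-4-ol (racemic) | COCOc1cccc2C(O)CC(C)(C)Oc12
F4 | step 3 | 8-(methoxymethoxy)-2,2-dimethyl-6-(4,4,5,5-tetramethyl-1,3,2-dioxaborolan-2-yl)chroman-4-ol (racemic) | COCOc1cc(B2OC(C)(C)C(C)(C)O2)cc2C(O)CC(C)(C)Oc12
F5 | step 3 | 3-[4-hydroxy-8-(methoxymethoxy)-2,2-dimethylchroman-6-yl]-5-methoxy-7-(methoxymethoxy)-4H-chromen-4-one (racemic) | COCOc1cc(OC)c2c(c1)occ(-c1cc(OCOC)c3OC(C)(C)CC(O)c3c1)c2=O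
F6 | step 8 | 5-methoxy-7-(methoxymethoxy)-3-[8-(methoxymethoxy)-2,2-dimethyl-2H-chromen-6-yl]-4-(trimethylsilyloxy)-2H-chromene | COc1cc(OCOC)cc2OCC(c3cc(OCOC)c4OC(C)(C)C=Cc4c3)=C(O[Si](C)(C)C)c12
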